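**Plan**

- Retrosynthesis: the C4–H and C4–CH(CH3)2 bonds go back to a C4 ketone. The dihydropyranone ring is then cut at O1–C2 and C2–C3, separating acetylsyncarpic acid from (1S,5R)-nopinone. These go back to 2,4,6-trihydroxyacetophenone (four C–CH3 bonds) and (+)-β-pinene (C2′=CH2).
- Enabling feature (chromene numbering O1, C2, C3, C4, C4a, C5–C8, C8a; pinane atoms primed): spiro C2 = C2′ carries both O1 and the C3 methylene of the pyran ring, so it is a masked ketone carbon. C3–C4 and O1–C8a=C4a map onto the acetyl group and the enolised β-dicarbonyl of the trione ring.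
- Forward: the trione ring arises by dearomatising tetramethylation and the two pinane rings come intact from β-pinene. The pyranone ring closes last (step 3) by condensation then oxa-Michael addition, and C4 is then taken from C=O to CH(i-Pr) in three steps.
- Stereochemistry: C1′ and C5′ come from (+)-β-pinene. C2 (S) comes from attack of O1 on the alkylidene face anti to the gem-dimethyl bridge under kinetic closure. C4 (R) comes from catalyst-controlled hydrogenation of C3=C4, because the spiro centre differentiates the two pyran faces only through the remote C1′/C3′ difference.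

Key step: step 3

Assumptions: (+)-β-pinene ((1R,5R), the less common antipode) is purchasable; in step 6 the (S)-ligand is taken to be the antipode that serves the C3′ face of 9, and its mirror image is used if the sense of induction proves opposite.

Step 1
Reactants: 1 (+)-β-pinene
Product: 3 (1S,5R)-nopinone, via secondary ozonide 2 (not isolated)
Conditions: O3, CH2Cl2, −78 °C; then PPh3, −78 °C → rt
Reagents that add atoms: ozone, [O-][O+]=O
Why: Ozonolysis of the exocyclic 1,1-disubstituted alkene with reductive cleavage of the ozonide excises the methylene carbon as formaldehyde and leaves the bicyclic skeleton and both bridgehead centres untouched.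

Step 2
Reactants: 4 2,4,6-trihydroxyacetophenone
Product: 5 acetylsyncarpic acid (2-acetyl-3-hydroxy-4,4,6,6-tetramethylcyclohex-2-ene-1,5-dione)
Conditions: MeI (excess), NaOMe, MeOH, 0 °C → reflux; aq. HCl work-up
Reagents that add atoms: iodomethane, CI
Why: Exhaustive C-methylation of the phloroglucinol polyanion (dearomatising alkylation) should stop at the bis-gem-dimethyl triketone because the acetyl-bearing carbon remains enolised, a known preparation of acylsyncarpic acids.

Step 3
Reactants: 5 acetylsyncarpic acid; 3 (1S,5R)-nopinone
Product: 7 spiro-chromane-4,5,7-trione (2S; O1 anti to the CMe2 bridge), via alkylidene triketone 6 (not isolated)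
Conditions: pyrrolidine (2 equiv), EtOH, 3 Å MS, 80 °C; then AcOH (4 equiv), 0 °C → rt
Reagents that add atoms: none
Why: Proposed new method: pyrrolidine should convert 3 into its iminium ion and 5 into the pyrrolidinium triketonate, whose acetyl methyl (the only α-CH in 5) attacks C2′; loss of the amine gives the exocyclic enone 6 (new C3=C2′ bond), which under excess amine should rest as its open triketonate salt and close only after buffering with AcOH, when the vinylogous-acid oxygen adds to C2′ and the resulting C3 enolate is protonated at once. The closest known reactions are the Kabbe synthesis of spiro-chroman-4-ones from 2-hydroxyaryl methyl ketones and cyclic ketones and the amine-mediated Claisen–Schmidt condensation of 2-acetyl-1,3-diones with aldehydes; what is new is the pairing of a much more acidic vinylogous acid with a hindered bicyclic ketone. The pyranone ring closes by 6-endo-trig oxa-Michael addition (equivalently oxa-6π closure of the dienol tautomer), forming O1–C2. The new stereocentre C2 is controlled by the pinane skeleton: O1 should enter on the alkylidene face anti to the gem-dimethyl bridge, whose syn-methyl screens the other face, as in hydroboration or epoxidation of β-pinene, and the E/Z geometry of 6 does not matter because C3 lies in the alkene plane. The step needs cross- rather than self-condensation, secured because 3 has a single, hindered enolisable methylene and the triketonate carbonyls are not electrophilic; it also needs kinetic rather than thermodynamic closure, secured by closing the ring cold in an acetic acid buffer in which no base is strong enough to re-enolise C3 and reopen the ring.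

Step 4
Reactants: 7 spiro-chromane-4,5,7-trione
Product: 8 C4 tertiary carbinol (4-hydroxy-4-isopropyl; both C4 epimers)
Conditions: i-PrMgCl, anhydrous CeCl3, THF, −78 → −40 °C; pH 7 phosphate buffer work-up; crude used directly
Reagents that add atoms: isopropylmagnesium chloride, CC(C)[Mg]Cl
Why: Organocerium 1,2-addition, in which the oxophilic and weakly basic isopropylcerium reagent should add to C4, the only carbonyl with a non-quaternary α-carbon and activated by chelation of Ce(III) between the C4 and C5 oxygens, rather than enolise C3; the configuration of the new carbinol centre is irrelevant because C4 becomes sp2 in step 5.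

Step 5
Reactants: 8 C4 tertiary carbinol
Product: 9 4-isopropyl-2H-pyran (C3=C4 alkene; 2S)
Conditions: Martin sulfurane (1.5 equiv), CH2Cl2, −20 → 0 °C; filtration through Et3N-deactivated silica; used at once
Reagents that add atoms: none
Why: Martin sulfurane dehydration of a tertiary alcohol, in which ionisation is assisted by the O1–C8a=C4a enol ether and the pseudoaxial C3–H is lost to give the linearly conjugated endocyclic diene (the exocyclic isopropylidene isomer would clash with the peri C5=O) at low temperature without acid, so the O1–C2 bond and the C2 configuration should survive.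

Step 6
Reactants: 9 4-isopropyl-2H-pyran
Product: 10 target, (2S,4R,1′S,5′R)-4-isopropyl-6,6,8,8,6′,6′-hexamethyl-3,4-dihydrospiro[chromene-2,2′-bicyclo[3.1.1]heptane]-5,7(6H,8H)-dione
Conditions: H2 (50 bar), [Ir(cod)((S)-tBu-PHOX)]BArF (3 mol%), CH2Cl2, rt
Reagents that add atoms: none
Why: Iridium–N,P-catalysed asymmetric hydrogenation of a cyclic trisubstituted alkene, in which the chiral catalyst rather than the weakly biased substrate should choose the face and add H2 syn to C3′ (placing i-Pr syn to C1′, C4 = R), while the tetrasubstituted C4a=C8a vinylogous ester, both ketones and the allylic C2–O1 bond (at risk of hydrogenolysis on Pd) are left alone.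

**Compound list**

1 | (+)-β-pinene, (1R,5R)-6,6-dimethyl-2-methylidenebicyclo[3.1.1]heptane | C=C1CC[C@@H]2C[C@H]1C2(C)C | starting material
2 | secondary ozonide of 1 (spiro-1,2,4-trioxolane at C2, both spiro epimers; formed in the flask) | C1OC2(CC[C@@H]3C[C@H]2C3(C)C)OO1 | intermediate
3 | (1S,5R)-nopinone, (1S,5R)-6,6-dimethylbicyclo[3.1.1]heptan-2-one | O=C1CC[C@@H]2C[C@H]1C2(C)C | intermediate
4 | 2,4,6-trihydroxyacetophenone | CC(=O)c1c(O)cc(O)cc1O | starting material
5 | acetylsyncarpic acid, 2-acetyl-3-hydroxy-4,4,6,6-tetramethylcyclohex-2-ene-1,5-dione | CC(=O)C1=C(O)C(C)(C)C(=O)C(C)(C)C1=O | intermediate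
6 | 2-{[(1S,5R)-6,6-dimethylbicyclo[3.1.1]heptan-2-ylidene]acetyl}-3-hydroxy-4,4,6,6-tetramethylcyclohex-2-ene-1,5-dione (open alkylidene triketone; E/Z at C3=C2′ not defined, both converge; formed in the flask) | O=C(C=C1CC[C@@H]2C[C@H]1C2(C)C)C1=C(O)C(C)(C)C(=O)C(C)(C)C1=O | intermediate
7 | (2S,1′S,5′R)-6,6,8,8,6′,6′-hexamethylspiro[chromane-2,2′-bicyclo[3.1.1]heptane]-4,5,7(6H,8H)-trione (O1 anti to the CMe2 bridge) | O=C1C[C@]2(CC[C@@H]3C[C@H]2C3(C)C)OC2=C1C(=O)C(C)(C)C(=O)C2(C)C | intermediate
8 | (2S,1′S,5′R)-4-hydroxy-4-isopropyl-6,6,8,8,6′,6′-hexamethyl-3,4-dihydrospiro[chromene-2,2′-bicyclo[3.1.1]heptane]-5,7(6H,8H)-dione (both C4 epimers) | CC(C)C1(O)C[C@]2(CC[C@@H]3C[C@H]2C3(C)C)OC2=C1C(=O)C(C)(C)C(=O)C2(C)C | intermediate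
9 | (2S,1′S,5′R)-4-isopropyl-6,6,8,8,6′,6′-hexamethylspiro[chromene-2,2′-bicyclo[3.1.1]heptane]-5,7(6H,8H)-dione (2H-pyran, C3=C4) | CC(C)C1=C[C@]2(CC[C@@H]3C[C@H]2C3(C)C)OC2=C1C(=O)C(C)(C)C(=O)C2(C)C | intermediate
10 | (2S,4R,1′S,5′R)-4-isopropyl-6,6,8,8,6′,6′-hexamethyl-3,4-dihydrospiro[chromene-2,2′-bicyclo[3.1.1]heptane]-5,7(6H,8H)-dione | CC(C)[C@H]1C[C@]2(CC[C@@H]3C[C@H]2C3(C)C)OC2=C1C(=O)C(C)(C)C(=O)C2(C)C | target

**Step count and risks**

Total steps: 6. Longest linear sequence: 5 (step 1 or step 2, then steps 3–6).

Steps most likely to fail:

1. Step 3. The acetyl methyl of the triketonate may be too weak a nucleophile for the hindered nopinone iminium ion, so that no condensation occurs, or closure may drift to thermodynamic control and erode C2. The fallback uses known reactions only and sets out from 3 and 5. Horner–Wadsworth–Emmons olefination of 3 (triethyl phosphonoacetate, NaH, THF, reflux) gives ethyl [(1S,5R)-6,6-dimethylbicyclo[3.1.1]heptan-2-ylidene]acetate F1. Saponification (LiOH, THF/H2O) gives the corresponding acid F2. In parallel, acid deacetylation of 5 (aq. HCl, reflux) gives syncarpic acid F3. Coupling of F2 with F3 (DCC, DMAP, CH2Cl2) gives the enol ester F4, which under the same DMAP catalysis undergoes the O→C acyl shift to the C-acyl triketone 6. The route is rejoined at 6, which is closed to 7 under the cold acetic acid buffer of step 3.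

2. Step 6. Turnover may be low at the hindered trisubstituted alkene, and facial selectivity may be poor if an unforeseen substrate preference opposes the catalyst. The 2H-pyran 9 may also lose C2 integrity through reversible oxa-6π ring opening if kept warm. The fallback reverses the order of bond formation at C4 so that carbon, not hydrogen, enters last, and it avoids 9 altogether; it sets out from 7. Luche reduction (NaBH4, CeCl3·7H2O, MeOH, −40 °C) gives the C4 carbinol F5. Ionisation with BF3·OEt2 in the presence of potassium isopropenyltrifluoroborate (MeCN/CH2Cl2, −40 → 0 °C) adds the carbon nucleophile to the vinylogous oxocarbenium ion and gives the 4-isopropenyl compound F6. Hydrogenation of its 1,1-disubstituted alkene (H2, RhCl(PPh3)3, benzene, rt) returns to the route at 10. Any intrinsic facial preference that gave the wrong C4 epimer under hydrogen delivery would favour the target in this sequence.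

3. Step 4. The reagent may act as a base at C3 (enolisation, possibly followed by β-elimination of O1 and ring opening) or as a hydride donor instead of adding to C4. The fallback turns enolisation to use and sets out from 7. Kinetic deprotonation and trapping (KHMDS, Comins' reagent, THF, −78 °C) gives the dienyl triflate F7. Negishi coupling with i-PrZnBr (Pd(OAc)2, CPhos, THF, rt) installs the isopropyl group and comes back to the route at 9, bypassing 8.

**Further compounds**

F1 | step 3 | ethyl [(1S,5R)-6,6-dimethylbicyclo[3.1.1]heptan-2-ylidene]acetate (E/Z mixture) | CCOC(=O)C=C1CC[C@@H]2C[C@H]1C2(C)C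
F2 | step 3 | [(1S,5R)-6,6-dimethylbicyclo[3.1.1]heptan-2-ylidene]acetic acid | OC(=O)C=C1CC[C@@H]2C[C@H]1C2(C)C
F3 | step 3 | syncarpic acid, 5-hydroxy-2,2,6,6-tetramethylcyclohex-4-ene-1,3-dione | CC1(C)C(=O)C=C(O)C(C)(C)C1=O
F4 | step 3 | syncarpic acid enol ester of F2 | O=C(C=C1CC[C@@H]2C[C@H]1C2(C)C)OC1=CC(=O)C(C)(C)C(=O)C1(C)C
F5 | step 6 | (2S,1′S,5′R)-4-hydroxy-6,6,8,8,6′,6′-hexamethyl-3,4-dihydrospiro[chromene-2,2′-bicyclo[3.1.1]heptane]-5,7(6H,8H)-dione (C4 epimers) | OC1C[C@]2(CC[C@@H]3C[C@H]2C3(C)C)OC2=C1C(=O)C(C)(C)C(=O)C2(C)C
F6 | step 6 | 4-isopropenyl analogue of 10 (same configuration at C2, C4, C1′, C5′) | CC(=C)[C@H]1C[C@]2(CC[C@@H]3C[C@H]2C3(C)C)OC2=C1C(=O)C(C)(C)C(=O)C2(C)C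
F7 | step 4 | C4 dienyl triflate of 7 (C3=C4) | O=S(=O)(OC1=C[C@]2(CC[C@@H]3C[C@H]2C3(C)C)OC2=C1C(=O)C(C)(C)C(=O)C2(C)C)C(F)(F)F
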